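**Assumptions (one line each)**
- 4-Bromo-2,6-diiodophenol and prenyl-Bpin are taken as catalogue compounds (the phenol is otherwise one step from 4-bromophenol with I2/H2O2).
- The target is the (2S)-flavanone, as read from the SMILES.

**Retrosynthetic overview**
1. Final step is global MOM removal from bis-MOM sophoranone 15.
2. The C2–C1' bond and the only stereocentre come from a Rh-catalysed asymmetric 1,4-addition of arylboronic acid 14 to chromone 8.
3. Chromone 8 comes from 7-hydroxychromone by O-reverse-prenylation, aromatic Claisen rearrangement to C8, and MOM protection.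
4. Boronic acid 14 comes from 4-bromo-2,6-diiodophenol by MOM protection, double I-selective Suzuki prenylation, and Br/Li exchange–borylation.
5. No ring is built de novo: the benzopyranone and the B-ring arene are purchased, and the pyranone C2=C3 is converted to the chiral dihydropyranone in the key step.

**Route**

Step 1
Reactants: 1 (2-methylbut-3-en-2-ol); 2 (di-tert-butyl dicarbonate)
Product: 3 (tert-butyl 2-methylbut-3-en-2-yl carbonate)
Conditions: n-BuLi, THF, 0 °C; then Boc2O, 0 °C → rt
Reagents that add atoms: Boc2O, CC(C)(C)OC(=O)OC(=O)OC(C)(C)C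
Why: Acylation of the lithium tert-alkoxide gives the allylic carbonate needed for Tsuji–Trost ionisation.

Step 2
Reactants: 4 (7-hydroxy-4H-chromen-4-one); 3
Product: 5 (7-[(2-methylbut-3-en-2-yl)oxy]-4H-chromen-4-one)
Conditions: Pd(PPh3)4 (3 mol%), THF, 0 °C → rt
Reagents that add atoms: carbonate 3, C=CC(C)(C)OC(=O)OC(C)(C)C (delivers the 1,1-dimethylallyl group; CO2 and t-BuOH are lost)
Why: Tsuji–Trost decarboxylative O-allylation; under kinetic control the phenoxide attacks the more substituted terminus of the 1,1-dimethyl-π-allyl-Pd, giving the tertiary (reverse-prenyl) ether.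

Step 3
Reactants: 5
Product: 6 (7-hydroxy-8-(3-methylbut-2-en-1-yl)-4H-chromen-4-one)
Conditions: PhNEt2, 130 °C
Reagents that add atoms: none
Why: Aromatic Claisen [3,3] rearrangement turns the reverse-prenyl ether into a C-prenyl group; C8 is favoured over C6 because the C7–C8 bond has the higher double-bond character in benzopyranones, as with 7-allyloxychromones and coumarins.

Step 4
Reactants: 6; 7 (chloromethyl methyl ether, MOMCl)
Product: 8 (7-(methoxymethoxy)-8-(3-methylbut-2-en-1-yl)-4H-chromen-4-one)
Conditions: MOMCl, i-Pr2NEt, CH2Cl2, 0 °C → rt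
Reagents that add atoms: MOMCl, COCCl
Why: Standard phenol O-alkylation (acetal protection); masking the phenol stops it deactivating the chromone or quenching the Rh–aryl in step 8.

Step 5
Reactants: 9 (4-bromo-2,6-diiodophenol); 7 (MOMCl)
Product: 10 (5-bromo-1,3-diiodo-2-(methoxymethoxy)benzene)
Conditions: NaH, MOMCl, THF/DMF, 0 °C → rt
Reagents that add atoms: MOMCl, COCCl
Why: Williamson-type MOM protection of an acidic, hindered phenol; the acetal survives the Pd, organolithium and Rh steps.

Step 6
Reactants: 10; 11 (prenylboronic acid pinacol ester, 2.3 equiv)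
Product: 12 (5-bromo-2-(methoxymethoxy)-1,3-bis(3-methylbut-2-en-1-yl)benzene)
Conditions: Pd(dppf)Cl2·CH2Cl2 (5 mol%), Cs2CO3, THF/H2O (10:1), 55 °C
Reagents that add atoms: prenyl-Bpin, CC(C)=CCB1OC(C)(C)C(C)(C)O1
Why: Double Suzuki–Miyaura coupling; C–I oxidative addition is much faster than at the electron-rich C–Br, and reductive elimination from the less hindered primary terminus of the prenyl-Pd gives the linear (α) prenyl arenes.

Step 7
Reactants: 12; 13 (triisopropyl borate)
Product: 14 ([4-(methoxymethoxy)-3,5-bis(3-methylbut-2-en-1-yl)phenyl]boronic acid)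
Conditions: n-BuLi, B(OiPr)3, THF, −78 °C; then sat. aq NH4Cl, 0 °C
Reagents that add atoms: triisopropyl borate, CC(C)OB(OC(C)C)OC(C)C; water, O
Why: Br/Li exchange with in situ borate trapping, then mild hydrolysis, gives the boronic acid; both positions ortho to OMOM are blocked and MOM survives the near-neutral work-up.

Step 8
Reactants: 8; 14 (2.5 equiv)
Product: 15 ((2S)-7-(methoxymethoxy)-2-[4-(methoxymethoxy)-3,5-bis(3-methylbut-2-en-1-yl)phenyl]-8-(3-methylbut-2-en-1-yl)chroman-4-one)
Conditions: [Rh(OH)(cod)]2 (2.5 mol%), (S)-MeO-F12-BIPHEP (5.5 mol%), CH2Cl2/H2O, 35 °C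
Reagents that add atoms: none beyond boronic acid 14 (water supplies only H at C3)
Why: Hayashi–Miyaura Rh-catalysed asymmetric 1,4-addition; the aryl-Rh adds to the C2 Re face of the chromone and the Rh enolate is protonated by water, setting C2 as S. The (S)-ligand is chosen by analogy with (S)-biaryl bisphosphines giving (S)-3-arylcyclohexanones; the sense should be confirmed by CD and the (R)-ligand used if it is opposite. Base-free conditions avoid retro-oxa-Michael racemisation, and the isolated trisubstituted prenyl alkenes do not insert.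

Step 9
Reactants: 15
Product: 16 (sophoranone, (2S)-7-hydroxy-2-[4-hydroxy-3,5-bis(3-methylbut-2-en-1-yl)phenyl]-8-(3-methylbut-2-en-1-yl)chroman-4-one)
Conditions: 3 M aq HCl, MeOH, rt → 40 °C, stopped at full conversion
Reagents that add atoms: none
Why: Acid-catalysed acetal hydrolysis removes both MOM groups; C2 epimerises only through base-mediated ring opening, so it is retained, and the prenyl groups tolerate brief dilute acid.

**Compound list**
1 | 2-methylbut-3-en-2-ol | CC(C)(O)C=C | starting material
2 | di-tert-butyl dicarbonate | CC(C)(C)OC(=O)OC(=O)OC(C)(C)C | starting material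
3 | tert-butyl 2-methylbut-3-en-2-yl carbonate | C=CC(C)(C)OC(=O)OC(C)(C)C | intermediate
4 | 7-hydroxy-4H-chromen-4-one | O=c1ccoc2cc(O)ccc12 | starting material
5 | 7-[(2-methylbut-3-en-2-yl)oxy]-4H-chromen-4-one | O=c1ccoc2cc(OC(C)(C)C=C)ccc12 | intermediate
6 | 7-hydroxy-8-prenyl-4H-chromen-4-one | O=c1ccoc2c(CC=C(C)C)c(O)ccc12 | intermediate
7 | chloromethyl methyl ether | COCCl | starting material
8 | 7-(methoxymethoxy)-8-prenyl-4H-chromen-4-one | COCOc1ccc2c(occc2=O)c1CC=C(C)C | intermediate
9 | 4-bromo-2,6-diiodophenol | Oc1c(I)cc(Br)cc1I | starting material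
10 | 5-bromo-1,3-diiodo-2-(methoxymethoxy)benzene | COCOc1c(I)cc(Br)cc1I | intermediate
11 | prenylboronic acid pinacol ester | CC(C)=CCB1OC(C)(C)C(C)(C)O1 | starting material
12 | 5-bromo-2-(methoxymethoxy)-1,3-diprenylbenzene | COCOc1c(CC=C(C)C)cc(Br)cc1CC=C(C)C | intermediate
13 | triisopropyl borate | CC(C)OB(OC(C)C)OC(C)C | starting material
14 | [4-(methoxymethoxy)-3,5-diprenylphenyl]boronic acid | COCOc1c(CC=C(C)C)cc(B(O)O)cc1CC=C(C)C | intermediate
15 | (2S)-7,4'-bis(methoxymethoxy)-8,3',5'-triprenylflavanone | CC(C)=CCc1cc([C@@H]2CC(=O)c3ccc(OCOC)c(CC=C(C)C)c3O2)cc(CC=C(C)C)c1OCOC | intermediate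
16 | sophoranone, (2S) | CC(C)=CCc1cc([C@@H]2CC(=O)c3ccc(O)c(CC=C(C)C)c3O2)cc(CC=C(C)C)c1O | target

**Totals**
- Total steps: 9
- Longest linear sequence: 6 (steps 1, 2, 3, 4, 8, 9)

**Three steps most likely to fail, with fallbacks**
1. Step 8. Risks are low chromone reactivity, protodeboronation of the electron-rich boronic acid, 1,2-over-addition, and insufficient ee or the wrong sense. Fallback: a chalcone route with resolution.
   - Formylate 12 (n-BuLi, DMF) to the aldehyde.
   - Condense it (Claisen–Schmidt) with 2-hydroxy-4-(methoxymethoxy)-3-prenylacetophenone, made from 2,4-dihydroxyacetophenone by the chemistry of steps 2–4.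
   - Cyclise with NaOAc to the racemic flavanone.
   - Resolve by Noyori–Ikariya asymmetric transfer hydrogenation (Ru–TsDPEN, HCO2H/Et3N), keeping the unreduced (S)-ketone.
2. Step 6. Risks are α/γ regioselectivity, I versus Br selectivity, and dehalogenation. Fallback: drop the cross-coupling and install the B-ring prenyls by two rounds of Pd O-reverse-prenylation and Claisen rearrangement on 4-bromophenol (as in steps 2–3), then MOM protection and borylation as before.
3. Step 9. Risks are acid-induced cyclisation of the ortho-prenyl phenols to 2,2-dimethylchromans, or slow MOM cleavage. Fallback: change the protecting-group plan to silyl ethers (TBS on 6, TIPS on 9), carried through steps 6–8 and removed with AcOH-buffered TBAF or HF·pyridine, so no protic acid is used.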